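**Assumptions.** The SMILES is read as (2Z,6E)-9-[(2R)-6-hydroxy-2,8-dimethyl-2H-chromen-2-yl]-6-methyl-2-(4-methylpent-3-enyl)nona-2,6-dienoic acid (CO2H cis to the C4 chain CH2). Commercial (R)-(−)-linalool of ≥97% ee is assumed; the product ee equals the linalool ee. Reagents that only appear over the arrow are named with SMILES but not numbered. The route has not been run; conditions are by analogy to standard precedent.

## Retrosynthetic overview

1. Cut the C2=C3 enoate: Z-selective Still–Gennari olefination of a chromene aldehyde with an α-homoprenyl phosphonoacetate, then one global deprotection.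
2. The aldehyde comes from linalool's own isopropylidene end: SeO2 E-allylic oxidation, bromide, two-carbon homologation with an acetaldehyde aza-enolate.
3. The stereocentre is bought as (R)-(−)-linalool. Its C–O, C–CH3, C–vinyl and C–CH2 bonds are never broken, so C3 of linalool becomes C2 of the chromene.
4. Ring order: the benzene ring is purchased (aminocresol → bromo-iodo arene). The pyran ring is closed by B-alkyl Suzuki (C4–C4a) then Pd C–O coupling (O1–C8a), then dehydrogenated with DDQ to the 2H-chromene.

## Route

**Step 1**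
Reactants: **1** 4-amino-3-methylphenol
Product: **2** 2-methyl-4-(triisopropylsilyloxy)aniline
Conditions: TIPSCl, imidazole, DMF, rt
Reagents that add atoms: triisopropylsilyl chloride, CC(C)[Si](Cl)(C(C)C)C(C)C
Why: Selective O-silylation of the phenol over the aniline; TIPS survives every later basic and oxidative step and falls off in the final hydroxide step.

**Step 2**
Reactants: **2**
Product: **3** 2-iodo-6-methyl-4-(triisopropylsilyloxy)aniline
Conditions: NIS (1.0 equiv), DMF, 0 °C
Reagents that add atoms: N-iodosuccinimide, O=C1CCC(=O)N1I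
Why: Electrophilic aromatic iodination directed by NH2 to its only free ortho position (para is blocked by OTIPS).

**Step 3**
Reactants: **3**
Product: **4** (4-bromo-3-iodo-5-methylphenoxy)triisopropylsilane
Conditions: t-BuONO, CuBr2, MeCN, 0 → 60 °C
Reagents that add atoms: copper(II) bromide, Br[Cu]Br
Why: Anhydrous Sandmeyer (Doyle) bromination converts NH2 to Br, giving the contiguous I / Br / CH3 pattern with the oxygen para to Br.

**Step 4**
Reactants: **5** (R)-(−)-linalool; **4**
Product: **6** (3R)-1-[2-bromo-3-methyl-5-(triisopropylsilyloxy)phenyl]-3,7-dimethyloct-6-en-3-ol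
Conditions: **5**, 9-BBN (2.2 equiv), THF, 0 °C → rt; then **4**, Pd(dppf)Cl2 (5 mol%), 3 M aq K3PO4, DMF, 50 °C
Reagents that add atoms: none (9-BBN delivers only H)
Why: 9-BBN hydroborates the vinyl group anti-Markovnikov and leaves the trisubstituted alkene; the B-alkyl Suzuki–Miyaura coupling is selective for C–I over the hindered C–Br. The carbinol stereocentre is untouched and stays R.

**Step 5**
Reactants: **6**
Product: **7** triisopropyl{[(2R)-2,8-dimethyl-2-(4-methylpent-3-enyl)-3,4-dihydro-2H-chromen-6-yl]oxy}silane
Conditions: Pd(OAc)2 (5 mol%), 2-(di-tert-butylphosphino)-1,1'-binaphthyl (6 mol%), Cs2CO3, PhMe, 80 °C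
Reagents that add atoms: none
Why: Buchwald intramolecular Pd-catalysed C–O coupling; a tertiary alkoxide has no β-hydride on the carbinol carbon. The aryl C–O bond is formed and the C2–O bond is not broken, so configuration is retained (2R).

**Step 6**
Reactants: **7**
Product: **8** triisopropyl{[(2R)-2,8-dimethyl-2-(4-methylpent-3-enyl)-2H-chromen-6-yl]oxy}silane
Conditions: DDQ (1.3 equiv), PhH, reflux
Reagents that add atoms: none
Why: DDQ dehydrogenation by hydride abstraction at benzylic C4 (cation stabilised by the ortho ring oxygen), then loss of H-3. C2 is quaternary and unaffected.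

**Step 7**
Reactants: **8**
Product: **9** (2E)-5-[(2R)-2,8-dimethyl-6-(triisopropylsilyloxy)-2H-chromen-2-yl]-2-methylpent-2-en-1-ol
Conditions: SeO2 (0.5 equiv), t-BuOOH, salicylic acid (cat.), CH2Cl2, rt; then NaBH4, MeOH, 0 °C
Reagents that add atoms: selenium dioxide, O=[Se]=O (O source), with tert-butyl hydroperoxide, CC(C)(C)OO, as terminal oxidant
Why: Sharpless–Umbreit allylic oxidation (ene / [2,3] shift) is selective for the E-methyl of the isopropylidene; NaBH4 returns any over-oxidised enal to the alcohol.

**Step 8**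
Reactants: **9**
Product: **10** {[(2R)-2-[(3E)-5-bromo-4-methylpent-3-enyl]-2,8-dimethyl-2H-chromen-6-yl]oxy}triisopropylsilane
Conditions: CBr4, PPh3, CH2Cl2, −20 → 0 °C (use crude)
Reagents that add atoms: carbon tetrabromide, BrC(Br)(Br)Br
Why: Neutral Appel bromination of a primary allylic alcohol, without allylic transposition or E/Z loss and without acid that could harm the chromene.

**Step 9**
Reactants: **10**; **11** acetaldehyde N-tert-butylimine
Product: **12** (4E)-7-[(2R)-2,8-dimethyl-6-(triisopropylsilyloxy)-2H-chromen-2-yl]-4-methylhept-4-enal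
Conditions: **11**, LDA, THF, −78 → 0 °C; then **10**, −78 → −20 °C; then aq oxalic acid / Et2O, rt
Reagents that add atoms: **11**, CC=NC(C)(C)C (its CH2–CH carbons are retained); water, O (aldehyde oxygen)
Why: Stork–Wittig metalloenamine alkylation; SN2 of the aza-enolate on the allylic bromide, then mild imine hydrolysis, gives the two-carbon-extended aldehyde in one operation.

**Step 10**
Reactants: **13** methyl bis(2,2,2-trifluoroethyl)phosphonoacetate; **14** 5-bromo-2-methylpent-2-ene
Product: **15** methyl 2-[bis(2,2,2-trifluoroethoxy)phosphoryl]-6-methylhept-5-enoate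
Conditions: NaH, DMSO, rt; then **14**, NaI (cat.), 50 °C
Reagents that add atoms: none beyond **13** and **14**
Why: C-alkylation of the stabilised phosphonoacetate anion with the homoprenyl halide (in-situ Finkelstein); slow addition limits dialkylation.

**Step 11**
Reactants: **12**; **15**
Product: **16** methyl (2Z,6E)-9-[(2R)-2,8-dimethyl-6-(triisopropylsilyloxy)-2H-chromen-2-yl]-6-methyl-2-(4-methylpent-3-enyl)nona-2,6-dienoate
Conditions: **15**, KHMDS, 18-crown-6, THF, −78 °C; then **12**, −78 °C
Reagents that add atoms: none beyond **12** and **15**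
Why: Still–Gennari olefination; the trifluoroethyl phosphonate under dissociating conditions gives kinetic syn-elimination, placing the ester cis to the β-alkyl chain (the required 2Z, angelate-type geometry).

**Step 12**
Reactants: **16**
Product: **17** (R)-sargachromenol
Conditions: LiOH·H2O (10 equiv), degassed THF/MeOH/H2O (3:1:1), 45 °C, Ar, dark; then aq citric acid to pH 3–4
Reagents that add atoms: lithium hydroxide / water, [Li+].[OH-] (one carboxyl oxygen)
Why: Saponification of the methyl ester and hydroxide cleavage of the base-labile aryl O–Si bond in one step. Argon and mild temperature protect the chromenol and the Z-enoate.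

## Compound list

1 | 4-amino-3-methylphenol | Cc1cc(O)ccc1N | starting material
2 | 2-methyl-4-(triisopropylsilyloxy)aniline | Cc1cc(O[Si](C(C)C)(C(C)C)C(C)C)ccc1N | intermediate
3 | 2-iodo-6-methyl-4-(triisopropylsilyloxy)aniline | Cc1cc(O[Si](C(C)C)(C(C)C)C(C)C)cc(I)c1N | intermediate
4 | (4-bromo-3-iodo-5-methylphenoxy)triisopropylsilane | Cc1cc(O[Si](C(C)C)(C(C)C)C(C)C)cc(I)c1Br | intermediate
5 | (R)-(−)-linalool | CC(C)=CCC[C@](O)(C)C=C | starting material
6 | (3R)-1-[2-bromo-3-methyl-5-(TIPSO)phenyl]-3,7-dimethyloct-6-en-3-ol | CC(C)=CCC[C@](O)(C)CCc1cc(O[Si](C(C)C)(C(C)C)C(C)C)cc(C)c1Br | intermediate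
7 | (2R)-2,8-dimethyl-2-(4-methylpent-3-enyl)-6-(TIPSO)chromane | CC(C)=CCC[C@]1(C)CCc2cc(O[Si](C(C)C)(C(C)C)C(C)C)cc(C)c2O1 | intermediate
8 | (2R)-2,8-dimethyl-2-(4-methylpent-3-enyl)-6-(TIPSO)-2H-chromene | CC(C)=CCC[C@]1(C)C=Cc2cc(O[Si](C(C)C)(C(C)C)C(C)C)cc(C)c2O1 | intermediate
9 | (2E)-5-[(2R)-2,8-dimethyl-6-(TIPSO)-2H-chromen-2-yl]-2-methylpent-2-en-1-ol | OC/C(C)=C/CC[C@]1(C)C=Cc2cc(O[Si](C(C)C)(C(C)C)C(C)C)cc(C)c2O1 | intermediate
10 | (2R)-2-[(3E)-5-bromo-4-methylpent-3-enyl]-2,8-dimethyl-6-(TIPSO)-2H-chromene | BrC/C(C)=C/CC[C@]1(C)C=Cc2cc(O[Si](C(C)C)(C(C)C)C(C)C)cc(C)c2O1 | intermediate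
11 | acetaldehyde N-tert-butylimine | CC=NC(C)(C)C | starting material
12 | (4E)-7-[(2R)-2,8-dimethyl-6-(TIPSO)-2H-chromen-2-yl]-4-methylhept-4-enal | O=CCC/C(C)=C/CC[C@]1(C)C=Cc2cc(O[Si](C(C)C)(C(C)C)C(C)C)cc(C)c2O1 | intermediate
13 | methyl bis(2,2,2-trifluoroethyl)phosphonoacetate | COC(=O)CP(=O)(OCC(F)(F)F)OCC(F)(F)F | starting material
14 | 5-bromo-2-methylpent-2-ene | CC(C)=CCCBr | starting material
15 | methyl 2-[bis(2,2,2-trifluoroethoxy)phosphoryl]-6-methylhept-5-enoate | COC(=O)C(CCC=C(C)C)P(=O)(OCC(F)(F)F)OCC(F)(F)F | intermediate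
16 | methyl (2Z,6E)-9-[(2R)-2,8-dimethyl-6-(TIPSO)-2H-chromen-2-yl]-6-methyl-2-(4-methylpent-3-enyl)nona-2,6-dienoate | CC(C)=CCC/C(=C/CC/C(C)=C/CC[C@]1(C)C=Cc2cc(O[Si](C(C)C)(C(C)C)C(C)C)cc(C)c2O1)C(=O)OC | intermediate
17 | (R)-sargachromenol | CC(C)=CCC/C(=C/CC/C(C)=C/CC[C@]1(C)C=Cc2cc(O)cc(C)c2O1)C(=O)O | target

## Summary

Total steps: 12. Longest linear sequence: 11 (steps 1–9, 11, 12); step 10 is a one-step side branch.

Three steps most likely to fail, each with a fallback that changes the approach:

1. **Step 6 (DDQ dehydrogenation).** Risks are oxidation of the silylated hydroquinone-type ring or allylic side reactions. Fallback: never pass through the chroman. Make the aryl tertiary allylic ether by Pd-catalysed asymmetric allylic etherification (Trost ligand) of 2-hydroxy-3-methyl-5-(TIPSO)benzaldehyde with geranyl methyl carbonate, methylenate the aldehyde (Wittig), and close the 2H-pyran directly by ring-closing metathesis to **8**. The stereocentre is then set by the catalyst, not by linalool.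
2. **Step 5 (Pd C–O closure onto a di-ortho-substituted, electron-rich aryl bromide).** Fallback: close the ring through the quinone. Run the step-4 Suzuki coupling with 1-bromo-2,5-dimethoxy-3-methylbenzene, oxidise to the p-quinone (CAN), and cyclise reductively (ascorbic acid, HCl/MeOH) via the 8a-hydroxy hemiketal. The tertiary C–O bond is again never broken (retention), giving the 6-hydroxychroman, which is then silylated.
3. **Step 11 (Z-selectivity and yield of the α-branched Still–Gennari olefination).** Fallback: set the geometry with a halide instead of a phosphonate. Z-selective α-iodo-Wittig of **12** with the iodo-ylide from (5-methylhex-4-enyl)triphenylphosphonium gives the (Z)-vinyl iodide (I cis to the chain). Stereoretentive carboxylation (t-BuLi then CO2, or Pd/CO/MeOH) then gives the acid directly.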